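**Retrosynthetic overview**
1. The quinone is unmasked last with (NH4)2Ce(NO3)6 from its 1,4-dimethoxynaphthalene. Just before that, one iridium-catalysed asymmetric hydrogenation of a pentaene saturates all five C=C bonds and sets C3', C7', C11' and C15' together.
2. The pentaene comes from an sp3–sp2 Negishi coupling (C14'–C15') of an alkylzinc, made from vitamin K2 (MK-4) truncated at its terminal isopropylidene, with a cyclopentenyl triflate.
3. The cyclopentene comes from the only ring-forming step. It is modelled on the presumed biosynthesis, in which a radical SAM-type ring synthase joins the C15' methyl carbon to the unactivated C18' methylene of a saturated isoprenoid segment. Here a copper carbenoid at that carbon inserts into C18'–H.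
4. The diazo β-keto sulfone comes from (R)-citronellyl bromide, which supplies C19', and the dianion of (phenylsulfonyl)acetone. The sulfone later leaves reductively and fixes the enol triflate regiochemistry.
5. Ring order: the naphthalene bicycle is bought intact in MK-4; the cyclopentane is formed in step 3.

Assumption (locants): C1'–C24' number the regular hexaprenyl chain from the quinone and C15a' is the former 15'-methyl carbon (ring CH2 between C15' and C18'); the target is 3'S,7'S,11'R,15'R,18'S,19'R with a cis-1,3-disubstituted ring.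
Assumption (ligand hand): the enantiomer of each chiral ligand in steps 3 and 10 is defined by what it must deliver; which hand that is has not been verified.

**Step 1**
Reactants: 1 1-(phenylsulfonyl)propan-2-one; 2 (6R)-8-bromo-2,6-dimethyloct-2-ene [(R)-citronellyl bromide]
Product: 4 (6S)-6,10-dimethyl-1-(phenylsulfonyl)undec-9-en-2-one, via sodium lithium dianion 3 (not isolated)
Conditions: NaH (1.1 equiv), THF, 0 °C; n-BuLi (1.05 equiv), 0 °C; then 2, 0 → 25 °C; 1 M HCl quench
Reagents that add atoms: none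
Why: γ-alkylation of a β-keto sulfone 1,3-dianion (Huckin–Weiler-type dianion alkylation), in which the less stabilised terminal carbanion displaces the primary bromide by SN2; the stereocentre of 2 (future C19') is remote and untouched, and its descriptor changes from R to S only because the CIP priorities change.

**Step 2**
Reactants: 4 (6S)-6,10-dimethyl-1-(phenylsulfonyl)undec-9-en-2-one
Product: 5 (6S)-1-diazo-6,10-dimethyl-1-(phenylsulfonyl)undec-9-en-2-one
Conditions: 4-acetamidobenzenesulfonyl azide (1.2 equiv), Et3N (1.5 equiv), MeCN, 0 → 25 °C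
Reagents that add atoms: 4-acetamidobenzenesulfonyl azide, CC(=O)Nc1ccc(cc1)S(=O)(=O)N=[N+]=[N-]
Why: Regitz diazo transfer to the doubly activated methylene between ketone and sulfone, with no stereocentre formed or touched.

**Step 3**
Reactants: 5 (6S)-1-diazo-6,10-dimethyl-1-(phenylsulfonyl)undec-9-en-2-one
Product: 6 (2R,3R)-3-[(2R)-6-methylhept-5-en-2-yl]-2-(phenylsulfonyl)cyclopentan-1-one
Conditions: CuCl2 (5 mol%), Na[B(3,5-(CF3)2C6H3)4] (6 mol%), 2,2'-(propane-2,2-diyl)bis[cis-4,5-diphenyl-4,5-dihydrooxazole] (6 mol%; the enantiomer that delivers (2R,3R)-6, with a first run to show which hand is the matched partner of the C6 stereocentre), CH2Cl2, 40 °C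
Reagents that add atoms: none
Why: Copper–bis(oxazoline)-catalysed intramolecular carbenoid 1,5 C–H insertion of an α-diazo-β-keto sulfone (a known, highly enantiocontrolled route to trans-2-sulfonyl-3-alkylcyclopentanones), which forges the biosynthetic C15a'–C18' bond on a saturated chain segment with retention at carbon; the chiral catalyst selects the pro-R hydrogen of the C5 methylene to set C18', C19' comes unchanged from citronellyl bromide, the sulfonyl group settles trans, five-ring insertion is preferred over the 1,6-insertion at the methine and over attack on the remote alkene, and the crystalline sulfone allows the diastereomer ratio to be raised by recrystallisation.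

**Step 4**
Reactants: 6 (2R,3R)-3-[(2R)-6-methylhept-5-en-2-yl]-2-(phenylsulfonyl)cyclopentan-1-one
Product: 8 (3R)-3-[(2R)-6-methylhept-5-en-2-yl]cyclopent-1-en-1-yl trifluoromethanesulfonate, via samarium enolate 7 (not isolated)
Conditions: 6 added dropwise to SmI2 (2.2 equiv), HMPA (4 equiv), THF, −78 °C (inverse addition); then N-(5-chloropyridin-2-yl)-bis(trifluoromethanesulfonyl)imide (Comins' reagent, 1.3 equiv), −78 → 0 °C
Reagents that add atoms: Comins' reagent, Clc1ccc(nc1)N(S(=O)(=O)C(F)(F)F)S(=O)(=O)C(F)(F)F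
Why: Proposed new method: two-electron reductive C–S cleavage of the α-sulfonyl ketone by divalent samarium expels benzenesulfinate and leaves the enolate with its double bond fixed at C15'=C15a', and O-sulfonylation then gives the single enol triflate regioisomer; inverse addition keeps the acidic starting sulfone from protonating the enolate, C18' is not acidic and is untouched, and the closest known reaction types are SmI2 reduction of α-heterosubstituted ketones with trapping of the samarium enolate and Comins triflation of metal enolates.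

**Step 5**
Reactants: 9 menatetrenone (vitamin K2, MK-4), 2-methyl-3-[(2E,6E,10E)-3,7,11,15-tetramethylhexadeca-2,6,10,14-tetraen-1-yl]naphthalene-1,4-dione
Product: 11 1,4-dimethoxy-2-methyl-3-[(2E,6E,10E)-3,7,11,15-tetramethylhexadeca-2,6,10,14-tetraen-1-yl]naphthalene, via menaquinol-4 10 (not isolated)
Conditions: Na2S2O4 (3 equiv), Bu4NBr (10 mol%), THF/H2O, 25 °C; then NaOH, Me2SO4 (4 equiv), 25 °C
Reagents that add atoms: dimethyl sulfate, COS(=O)(=O)OC
Why: Dithionite reduction of the quinone followed in the same flask by phase-transfer Williamson O-methylation of the air-sensitive hydroquinone, which protects the quinone from the organometallic, hydride and hydrogenation steps and leaves the E-alkenes alone.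

**Step 6**
Reactants: 11 1,4-dimethoxy-2-methyl-3-[(2E,6E,10E)-3,7,11,15-tetramethylhexadeca-2,6,10,14-tetraen-1-yl]naphthalene
Product: 13 2-[(2E,6E,10E)-13-(3,3-dimethyloxiran-2-yl)-3,7,11-trimethyltrideca-2,6,10-trien-1-yl]-1,4-dimethoxy-3-methylnaphthalene (racemic at the oxirane CH), via bromohydrin 12 (not isolated)
Conditions: N-bromosuccinimide (1.05 equiv), THF/H2O (3:1), 0 °C; then K2CO3, MeOH, 25 °C
Reagents that add atoms: water, O
Why: Van Tamelen terminal-selective bromohydrin formation (in aqueous medium the coiled polyene exposes only its terminal trisubstituted alkene; Markovnikov opening of the bromonium ion by water) followed by base-induced epoxide closure; the new oxirane stereocentre is irrelevant because that carbon becomes the aldehyde carbon in step 7.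

**Step 7**
Reactants: 13 2-[(2E,6E,10E)-13-(3,3-dimethyloxiran-2-yl)-3,7,11-trimethyltrideca-2,6,10-trien-1-yl]-1,4-dimethoxy-3-methylnaphthalene
Product: 15 (4E,8E,12E)-14-(1,4-dimethoxy-3-methylnaphthalen-2-yl)-4,8,12-trimethyltetradeca-4,8,12-trien-1-ol, via aldehyde 14 (not isolated)
Conditions: H5IO6 (1.2 equiv), THF/Et2O, 0 °C; then NaBH4 (1.5 equiv), MeOH, 0 °C
Reagents that add atoms: water, O
Why: Periodic acid opens the epoxide to the glycol and cleaves it (Malaprade cleavage) to the C14' aldehyde and acetone, and borohydride reduces the aldehyde in the same flask, so the chain now ends exactly at C14' with the three E-alkenes intact.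

**Step 8**
Reactants: 15 (4E,8E,12E)-14-(1,4-dimethoxy-3-methylnaphthalen-2-yl)-4,8,12-trimethyltetradeca-4,8,12-trien-1-ol
Product: 16 2-[(2E,6E,10E)-14-iodo-3,7,11-trimethyltetradeca-2,6,10-trien-1-yl]-1,4-dimethoxy-3-methylnaphthalene
Conditions: I2 (1.2 equiv), PPh3 (1.2 equiv), imidazole (1.5 equiv), CH2Cl2, 0 → 25 °C
Reagents that add atoms: iodine, II
Why: Appel-type (Garegg–Samuelsson) iodination of a primary alcohol through the alkoxyphosphonium ion under neutral conditions that leave the trisubstituted alkenes and aryl ethers untouched.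

**Step 9**
Reactants: 16 2-[(2E,6E,10E)-14-iodo-3,7,11-trimethyltetradeca-2,6,10-trien-1-yl]-1,4-dimethoxy-3-methylnaphthalene; 8 (3R)-3-[(2R)-6-methylhept-5-en-2-yl]cyclopent-1-en-1-yl trifluoromethanesulfonate
Product: 18 1,4-dimethoxy-2-methyl-3-[(2E,6E,10E)-3,7,11-trimethyl-14-{(3R)-3-[(2R)-6-methylhept-5-en-2-yl]cyclopent-1-en-1-yl}tetradeca-2,6,10-trien-1-yl]naphthalene, via alkylzinc iodide 17 (not isolated)
Conditions: Zn dust (2 equiv), LiCl (1.5 equiv), THF, 40 °C; then 8, Pd(OAc)2 (3 mol%), 2-dicyclohexylphosphino-2',6'-dimethoxybiphenyl (6 mol%), THF, 25 → 40 °C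
Reagents that add atoms: none
Why: Negishi sp3–sp2 cross-coupling (zinc insertion into the primary iodide, oxidative addition of zerovalent palladium to the enol triflate, transmetalation, reductive elimination) joins C14' to C15' and places the ring double bond at C15'=C15a' with no isomerisation; no stereocentre is formed and C18' and C19' are untouched.

**Step 10**
Reactants: 18 1,4-dimethoxy-2-methyl-3-[(2E,6E,10E)-3,7,11-trimethyl-14-{(3R)-3-[(2R)-6-methylhept-5-en-2-yl]cyclopent-1-en-1-yl}tetradeca-2,6,10-trien-1-yl]naphthalene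
Product: 19 1,4-dimethoxy-2-methyl-3-[(3S,7S,11R)-3,7,11-trimethyl-14-{(1R,3S)-3-[(2R)-6-methylheptan-2-yl]cyclopentyl}tetradecyl]naphthalene
Conditions: H2 (50 bar), [Ir(cod)(L)][B(3,5-(CF3)2C6H3)4] (3 mol%), L = 8-(di-o-tolylphosphinooxy)-2-phenyl-5,6,7,8-tetrahydroquinoline in the enantiomeric form opposite to the one that turns all-E farnesyl-type chains into the natural R,R tocopherol-type chain, CH2Cl2, 25 °C
Reagents that add atoms: none
Why: Iridium P,N-catalysed asymmetric hydrogenation of unfunctionalised trisubstituted alkenes (Pfaltz type), in which the face is fixed by the position of the lone vinylic hydrogen, so one ligand hand gives the same spatial sense at C3', C7' and C11' from the three E-alkenes; the ring alkene, whose vinylic hydrogen sits on C15a' with ring carbon C16' trans to it, presents the same local pattern and takes up H2 on the face anti to the C18' substituent (catalyst and substrate matched), giving the cis ring with C15' R, while the terminal isopropylidene becomes isopropyl without a stereocentre.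

**Step 11**
Reactants: 19 1,4-dimethoxy-2-methyl-3-[(3S,7S,11R)-3,7,11-trimethyl-14-{(1R,3S)-3-[(2R)-6-methylheptan-2-yl]cyclopentyl}tetradecyl]naphthalene
Product: 20 2-methyl-3-[(3S,7S,11R)-3,7,11-trimethyl-14-{(1R,3S)-3-[(2R)-6-methylheptan-2-yl]cyclopentyl}tetradecyl]naphthalene-1,4-dione (CNP0182328.1)
Conditions: (NH4)2Ce(NO3)6 (2.5 equiv), MeCN/H2O (4:1), 0 °C
Reagents that add atoms: water, O
Why: Oxidative demethylation of a 1,4-dimethoxyarene by tetravalent cerium (two one-electron oxidations with water attack at the ipso carbons and loss of methanol) gives the naphthoquinone; the saturated side chain and its six stereocentres are inert.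

**Compound list**
1 | 1-(phenylsulfonyl)propan-2-one | CC(=O)CS(=O)(=O)c1ccccc1 | starting material
2 | (6R)-8-bromo-2,6-dimethyloct-2-ene, (R)-citronellyl bromide | BrCC[C@H](C)CCC=C(C)C | starting material
3 | sodium lithium 1,3-dianion of 1 | [Na+].[Li+].[CH2-]C(=O)[CH-]S(=O)(=O)c1ccccc1 | intermediate (not isolated)
4 | (6S)-6,10-dimethyl-1-(phenylsulfonyl)undec-9-en-2-one | O=C(CS(=O)(=O)c1ccccc1)CCC[C@H](C)CCC=C(C)C | intermediate
5 | (6S)-1-diazo-6,10-dimethyl-1-(phenylsulfonyl)undec-9-en-2-one | O=C(C(=[N+]=[N-])S(=O)(=O)c1ccccc1)CCC[C@H](C)CCC=C(C)C | intermediate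
6 | (2R,3R)-3-[(2R)-6-methylhept-5-en-2-yl]-2-(phenylsulfonyl)cyclopentan-1-one | O=C1CC[C@H]([C@H](C)CCC=C(C)C)[C@H]1S(=O)(=O)c1ccccc1 | intermediate
7 | diiodosamarium (3R)-3-[(2R)-6-methylhept-5-en-2-yl]cyclopent-1-en-1-olate (trivalent samarium enolate) | I[Sm](I)OC1=C[C@@H]([C@H](C)CCC=C(C)C)CC1 | intermediate (not isolated)
8 | (3R)-3-[(2R)-6-methylhept-5-en-2-yl]cyclopent-1-en-1-yl trifluoromethanesulfonate | FC(F)(F)S(=O)(=O)OC1=C[C@@H]([C@H](C)CCC=C(C)C)CC1 | intermediate
9 | menatetrenone (MK-4), 2-methyl-3-[(2E,6E,10E)-3,7,11,15-tetramethylhexadeca-2,6,10,14-tetraen-1-yl]naphthalene-1,4-dione | CC1=C(C/C=C(\C)CC/C=C(\C)CC/C=C(\C)CCC=C(C)C)C(=O)c2ccccc2C1=O | starting material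
10 | menaquinol-4, 2-methyl-3-[(2E,6E,10E)-3,7,11,15-tetramethylhexadeca-2,6,10,14-tetraen-1-yl]naphthalene-1,4-diol | Cc1c(C/C=C(\C)CC/C=C(\C)CC/C=C(\C)CCC=C(C)C)c(O)c2ccccc2c1O | intermediate (not isolated)
11 | 1,4-dimethoxy-2-methyl-3-[(2E,6E,10E)-3,7,11,15-tetramethylhexadeca-2,6,10,14-tetraen-1-yl]naphthalene | COc1c(C)c(C/C=C(\C)CC/C=C(\C)CC/C=C(\C)CCC=C(C)C)c(OC)c2ccccc12 | intermediate
12 | (6E,10E,14E)-3-bromo-16-(1,4-dimethoxy-3-methylnaphthalen-2-yl)-2,6,10,14-tetramethylhexadeca-6,10,14-trien-2-ol (racemic) | COc1c(C)c(C/C=C(\C)CC/C=C(\C)CC/C=C(\C)CCC(Br)C(C)(C)O)c(OC)c2ccccc12 | intermediate (not isolated)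
13 | 2-[(2E,6E,10E)-13-(3,3-dimethyloxiran-2-yl)-3,7,11-trimethyltrideca-2,6,10-trien-1-yl]-1,4-dimethoxy-3-methylnaphthalene (racemic) | COc1c(C)c(C/C=C(\C)CC/C=C(\C)CC/C=C(\C)CCC3OC3(C)C)c(OC)c2ccccc12 | intermediate
14 | (4E,8E,12E)-14-(1,4-dimethoxy-3-methylnaphthalen-2-yl)-4,8,12-trimethyltetradeca-4,8,12-trienal | COc1c(C)c(C/C=C(\C)CC/C=C(\C)CC/C=C(\C)CCC=O)c(OC)c2ccccc12 | intermediate (not isolated)
15 | (4E,8E,12E)-14-(1,4-dimethoxy-3-methylnaphthalen-2-yl)-4,8,12-trimethyltetradeca-4,8,12-trien-1-ol | COc1c(C)c(C/C=C(\C)CC/C=C(\C)CC/C=C(\C)CCCO)c(OC)c2ccccc12 | intermediate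
16 | 2-[(2E,6E,10E)-14-iodo-3,7,11-trimethyltetradeca-2,6,10-trien-1-yl]-1,4-dimethoxy-3-methylnaphthalene | COc1c(C)c(C/C=C(\C)CC/C=C(\C)CC/C=C(\C)CCCI)c(OC)c2ccccc12 | intermediate
17 | [(4E,8E,12E)-14-(1,4-dimethoxy-3-methylnaphthalen-2-yl)-4,8,12-trimethyltetradeca-4,8,12-trien-1-yl]zinc iodide | COc1c(C)c(C/C=C(\C)CC/C=C(\C)CC/C=C(\C)CCC[Zn]I)c(OC)c2ccccc12 | intermediate (not isolated)
18 | 1,4-dimethoxy-2-methyl-3-[(2E,6E,10E)-3,7,11-trimethyl-14-{(3R)-3-[(2R)-6-methylhept-5-en-2-yl]cyclopent-1-en-1-yl}tetradeca-2,6,10-trien-1-yl]naphthalene | COc1c(C)c(C/C=C(\C)CC/C=C(\C)CC/C=C(\C)CCCC3=C[C@@H]([C@H](C)CCC=C(C)C)CC3)c(OC)c2ccccc12 | intermediate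
19 | 1,4-dimethoxy-2-methyl-3-[(3S,7S,11R)-3,7,11-trimethyl-14-{(1R,3S)-3-[(2R)-6-methylheptan-2-yl]cyclopentyl}tetradecyl]naphthalene | COc1c(C)c(CC[C@@H](C)CCC[C@@H](C)CCC[C@@H](C)CCC[C@@H]3CC[C@H]([C@H](C)CCCC(C)C)C3)c(OC)c2ccccc12 | intermediate
20 | 2-methyl-3-[(3S,7S,11R)-3,7,11-trimethyl-14-{(1R,3S)-3-[(2R)-6-methylheptan-2-yl]cyclopentyl}tetradecyl]naphthalene-1,4-dione | CC1=C(CC[C@@H](C)CCC[C@@H](C)CCC[C@@H](C)CCC[C@@H]2CC[C@H]([C@H](C)CCCC(C)C)C2)C(=O)c2ccccc2C1=O | target

**Step count and risks**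
Total steps: 11. Longest linear sequence: 7 (steps 1–4, 9, 10, 11; the branch through steps 5–8 is equally long).

Most likely to fail, first: step 3. The catalyst must choose between two diastereotopic C–H bonds next to an existing stereocentre, and the ligand hand is untested. The fallback sets out from 5 and comes back at 8; it moves control of C18' from the insertion to a catalytic conjugate reduction. Diazo compound 5 is cyclised with achiral Rh2(OAc)4 in CH2Cl2, giving 6 mixed with its ring epimer (2S,3S)-3-[(2R)-6-methylhept-5-en-2-yl]-2-(phenylsulfonyl)cyclopentan-1-one F1. The mixture is reduced with SmI2 as in step 4, but the enolate is silylated with Me3SiCl to trimethyl({3-[(2R)-6-methylhept-5-en-2-yl]cyclopent-1-en-1-yl}oxy)silane F2, as both C3 epimers. Saegusa–Ito oxidation with Pd(OAc)2 in MeCN erases C18' and gives 3-[(2R)-6-methylhept-5-en-2-yl]cyclopent-2-en-1-one F3. Copper hydride asymmetric conjugate reduction (CuCl, NaOt-Bu, the p-tol-BINAP enantiomer that delivers hydride to the required face, Ph2SiH2) resets C18' and gives the regiodefined silyl enol ether ({(3R)-3-[(2R)-6-methylhept-5-en-2-yl]cyclopent-1-en-1-yl}oxy)diphenylsilane F4. MeLi cleaves it to lithium (3R)-3-[(2R)-6-methylhept-5-en-2-yl]cyclopent-1-en-1-olate F5, which Comins' reagent converts into 8.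

Second: step 4. Trapping a samarium enolate as its triflate is unproven, and proton transfer from unreacted 6 can compete. The fallback sets out from 6 and comes back at 18; it keeps the sulfone through the coupling. Sulfone 6 is O-triflated (NaH, PhNTf2, THF) to (3R)-3-[(2R)-6-methylhept-5-en-2-yl]-2-(phenylsulfonyl)cyclopent-1-en-1-yl trifluoromethanesulfonate F6. Negishi coupling with 17 under the step 9 conditions gives the vinyl sulfone 1,4-dimethoxy-2-methyl-3-[(2E,6E,10E)-3,7,11-trimethyl-14-{(3R)-3-[(2R)-6-methylhept-5-en-2-yl]-2-(phenylsulfonyl)cyclopent-1-en-1-yl}tetradeca-2,6,10-trien-1-yl]naphthalene F7. Reductive desulfonylation with sodium amalgam (Na/Hg, Na2HPO4 buffer, MeOH/THF, −20 °C) then gives 18.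

Third: step 10. Five alkenes of three kinds must all be reduced with one ligand hand, and the ring face relies on the matched-pair analysis. The fallback sets out from 15 and comes back at 19; it separates chain and ring stereocontrol. Trienol 15 is hydrogenated first with the same iridium catalyst (a plain all-E triene of the tocopherol side-chain type) to (4R,8R,12S)-14-(1,4-dimethoxy-3-methylnaphthalen-2-yl)-4,8,12-trimethyltetradecan-1-ol F8. Iodination as in step 8 gives 2-[(3S,7R,11R)-14-iodo-3,7,11-trimethyltetradecyl]-1,4-dimethoxy-3-methylnaphthalene F9. Zinc insertion gives [(4R,8R,12S)-14-(1,4-dimethoxy-3-methylnaphthalen-2-yl)-4,8,12-trimethyltetradecyl]zinc iodide F10. Negishi coupling with 8 gives 1,4-dimethoxy-2-methyl-3-[(3S,7S,11R)-3,7,11-trimethyl-14-{(3R)-3-[(2R)-6-methylhept-5-en-2-yl]cyclopent-1-en-1-yl}tetradecyl]naphthalene F11. Its two remaining C=C bonds are then hydrogenated on their own, with the same chiral catalyst or with achiral [Ir(cod)(PCy3)(pyridine)]PF6 relying on addition anti to the C18' substituent, to give 19.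

**Further compounds**
F1 | step 3 | (2S,3S)-3-[(2R)-6-methylhept-5-en-2-yl]-2-(phenylsulfonyl)cyclopentan-1-one | O=C1CC[C@@H]([C@H](C)CCC=C(C)C)[C@@H]1S(=O)(=O)c1ccccc1
F2 | step 3 | trimethyl({3-[(2R)-6-methylhept-5-en-2-yl]cyclopent-1-en-1-yl}oxy)silane (both C3 epimers) | C[Si](C)(C)OC1=CC([C@H](C)CCC=C(C)C)CC1
F3 | step 3 | 3-[(2R)-6-methylhept-5-en-2-yl]cyclopent-2-en-1-one | O=C1C=C([C@H](C)CCC=C(C)C)CC1
F4 | step 3 | ({(3R)-3-[(2R)-6-methylhept-5-en-2-yl]cyclopent-1-en-1-yl}oxy)diphenylsilane | [H][Si](OC1=C[C@@H]([C@H](C)CCC=C(C)C)CC1)(c1ccccc1)c1ccccc1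
F5 | step 3 | lithium (3R)-3-[(2R)-6-methylhept-5-en-2-yl]cyclopent-1-en-1-olate | [Li+].[O-]C1=C[C@@H]([C@H](C)CCC=C(C)C)CC1
F6 | step 4 | (3R)-3-[(2R)-6-methylhept-5-en-2-yl]-2-(phenylsulfonyl)cyclopent-1-en-1-yl trifluoromethanesulfonate | FC(F)(F)S(=O)(=O)OC1=C(S(=O)(=O)c2ccccc2)[C@@H]([C@H](C)CCC=C(C)C)CC1
F7 | step 4 | 1,4-dimethoxy-2-methyl-3-[(2E,6E,10E)-3,7,11-trimethyl-14-{(3R)-3-[(2R)-6-methylhept-5-en-2-yl]-2-(phenylsulfonyl)cyclopent-1-en-1-yl}tetradeca-2,6,10-trien-1-yl]naphthalene | COc1c(C)c(C/C=C(\C)CC/C=C(\C)CC/C=C(\C)CCCC3=C(S(=O)(=O)c4ccccc4)[C@@H]([C@H](C)CCC=C(C)C)CC3)c(OC)c2ccccc12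
F8 | step 10 | (4R,8R,12S)-14-(1,4-dimethoxy-3-methylnaphthalen-2-yl)-4,8,12-trimethyltetradecan-1-ol | COc1c(C)c(CC[C@@H](C)CCC[C@@H](C)CCC[C@@H](C)CCCO)c(OC)c2ccccc12
F9 | step 10 | 2-[(3S,7R,11R)-14-iodo-3,7,11-trimethyltetradecyl]-1,4-dimethoxy-3-methylnaphthalene | COc1c(C)c(CC[C@@H](C)CCC[C@@H](C)CCC[C@@H](C)CCCI)c(OC)c2ccccc12
F10 | step 10 | [(4R,8R,12S)-14-(1,4-dimethoxy-3-methylnaphthalen-2-yl)-4,8,12-trimethyltetradecyl]zinc iodide | COc1c(C)c(CC[C@@H](C)CCC[C@@H](C)CCC[C@@H](C)CCC[Zn]I)c(OC)c2ccccc12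
F11 | step 10 | 1,4-dimethoxy-2-methyl-3-[(3S,7S,11R)-3,7,11-trimethyl-14-{(3R)-3-[(2R)-6-methylhept-5-en-2-yl]cyclopent-1-en-1-yl}tetradecyl]naphthalene | COc1c(C)c(CC[C@@H](C)CCC[C@@H](C)CCC[C@@H](C)CCCC3=C[C@@H]([C@H](C)CCC=C(C)C)CC3)c(OC)c2ccccc12
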